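**Retrosynthetic overview**

1. The CH2 bridge is cut last (elimination–addition of a Mannich base): target ⇒ butanoylfilicinic acid 11 (ring A; locants C1 = ring C=O, C2 = butanoyl-bearing carbon, C3 = C–OH, C4 = free CH, C5 = C–OH, C6 = CMe2) + aminomethylated acetylfilicinic acid 15 (ring B).
2. Ring A ⇒ formal [4+2] of butanoylketene (C1 and C2 with the butanoyl group, released from dioxinone 3) with the 1,3-bis(silyloxy)diene 7 of methyl 4-methyl-3-oxopentanoate (C3–C6). One operation forms the C1–C6 bond (ring carbonyl carbon to CMe2) and the C2–C3 bond (butanoyl-bearing carbon to the C–OH carbon).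
3. Enabling feature: ring A is an enolised 2-acylcyclohexane-1,3,5-trione whose carbonyl carbons C1, C3 and C5 alternate with C2, C4 and the quaternary C6(CH3)2. Every ring bond is therefore an acyl–α-carbon (Claisen) bond, and C6, carrying no hydrogen, can neither let the ring aromatise nor compete as an enolisation site.
4. Ring B comes from 2',4',6'-trihydroxyacetophenone by dearomatising gem-dimethylation. Order: ring A de novo (steps 1–4), ring B (steps 5–6), bridge last (step 7). The bridge and ring B are kept off the diene because free enol OH groups would protonate 7 and consume the ketene; C4–H of ring A is the only nucleophilic ring position left for the final union.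

Key step: step 4

Remark (assumption): the target has no stereocentre (achiral, drawn as one enol tautomer), so no step needs stereocontrol; all SMILES keep the tautomer of the target.

**Step 1**
Reactants: 1 2,2,6-trimethyl-4H-1,3-dioxin-4-one
Product: 3 2,2-dimethyl-6-propyl-4H-1,3-dioxin-4-one, via lithium dienolate 2 (not isolated)
Conditions: LDA (1.1 equiv), THF–DMPU, −78 °C; EtI, −78 → −30 °C
Reagents that add atoms: ethyl iodide, CCI
Why: Vinylogous (γ) alkylation of the extended lithium enolate of the dioxinone, the usual entry to 6-alkyl dioxinones; the polar co-solvent and the soft iodide should favour γ- over α-attack.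

**Step 2**
Reactants: 4 methyl 4-methyl-3-oxopentanoate
Product: 5 methyl 4-methyl-3-(trimethylsilyloxy)pent-2-enoate (E/Z mixture, geometry immaterial)
Conditions: TMSCl, Et3N, hexane, rt; filtration
Reagents that add atoms: chlorotrimethylsilane, C[Si](C)(C)Cl
Why: O-Silylation of the β-keto ester enol under soft enolisation, the first half of the standard preparation of 1,3-bis(silyloxy)dienes.

**Step 3**
Reactants: 5 methyl 4-methyl-3-(trimethylsilyloxy)pent-2-enoate
Product: 7 1-methoxy-4-methyl-1,3-bis(trimethylsilyloxy)penta-1,3-diene, via lithium dienolate 6 (not isolated)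
Conditions: LDA, THF, −78 °C; TMSCl, −78 → 0 °C; non-aqueous work-up
Reagents that add atoms: chlorotrimethylsilane, C[Si](C)(C)Cl
Why: Kinetic γ-deprotonation of the β-silyloxy enoate (the isopropyl methine is its only acidic sp3 C–H) and O-silylation of the extended enolate, the second half of the standard bis(silyloxy)diene preparation (masked β-keto ester dianion).

**Step 4**
Reactants: 7 1-methoxy-4-methyl-1,3-bis(trimethylsilyloxy)penta-1,3-diene (1.5 equiv), 3 2,2-dimethyl-6-propyl-4H-1,3-dioxin-4-one
Product: 11 2-butanoyl-3,5-dihydroxy-6,6-dimethylcyclohexa-2,4-dien-1-one (butanoylfilicinic acid), via butanoylketene 8 (not isolated), via bis-silyl adduct 9 (not isolated), via triketo ester 10 (not isolated)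
Conditions: PhMe, 110 °C, slow addition of 3 to 7 (− acetone); then Mg(OMe)2 (3 equiv), MeOH, 65 °C; 1 M HCl
Reagents that add atoms: none
Why: Proposed new method: thermal retro-[4+2] of 3 releases butanoylketene 8, and the Me2C= terminus of 7 (the γ-carbon of a masked β-keto ester dianion) adds to its sp ketene carbon with O-to-O silyl transfer, forming the C1–C6 bond of ring A in 9; a hetero-[4+2] or [2+2] adduct of 8 across the same enol ether would open to the same chain on desilylation. Mg(OMe)2 then unmasks the chelated triketo ester 10, whose butanoyl-flanked CH2 attacks the ester carbon in a 6-(enolexo)-exo-trig Claisen (Dieckmann) closure that forms the C2–C3 bond, expels methoxide and leaves the ring as its stabilised dianion. The closest known reaction types are the capture of dioxinone-derived acylketenes by silyl enol ethers and ketene acetals, the γ-acylation of 1,3-bis(silyloxy)dienes by acyl chlorides, and the magnesium-methoxide-mediated biomimetic Claisen cyclisation of 3,5,7-triketo esters to acylphloroglucinols; their merger into a formal Diels–Alder addition across the C=C bond of a ketene is the new element. No stereocentre is created. The step needs γ- rather than α-acylation of the diene, which vinylogy should secure (largest HOMO coefficient at the terminal carbon, and a Me2C= terminus behaves like an isobutyrate silyl ketene acetal toward a small sp electrophile), and Claisen rather than aldol closure, which the quaternary C6 (no enolisation toward C6, no aromatisation of an aldol product) and magnesium chelation of both 1,3-dicarbonyl units (ester as the only free electrophile, trione dianion as thermodynamic sink) should secure.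

**Step 5**
Reactants: 12 2',4',6'-trihydroxyacetophenone
Product: 14 2-acetyl-3,5-dihydroxy-6,6-dimethylcyclohexa-2,4-dien-1-one (acetylfilicinic acid), via mono-C-methyl ketone 13 (not isolated)
Conditions: NaOMe (3 equiv), MeI (2.1 equiv), MeOH, 0 °C → rt; 1 M HCl; chromatography
Reagents that add atoms: iodomethane, CI
Why: Base-mediated C-methylation of the acylphloroglucinol polyanion (dearomatising gem-dimethylation): the second methyl enters at the already methylated carbon and gives the non-aromatic β-triketone, whose stabilised dianion should be methylated more slowly.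

**Step 6**
Reactants: 14 2-acetyl-3,5-dihydroxy-6,6-dimethylcyclohexa-2,4-dien-1-one
Product: 15 2-acetyl-4-[(dimethylamino)methyl]-3,5-dihydroxy-6,6-dimethylcyclohexa-2,4-dien-1-one (zwitterionic Mannich base)
Conditions: CH2=NMe2+ I−, i-Pr2NEt, CH2Cl2, 0 °C → rt
Reagents that add atoms: N,N-dimethylmethyleneiminium iodide (Eschenmoser's salt), C=[N+](C)C.[I-]
Why: Mannich aminomethylation with a preformed iminium salt at the only ring CH (C4, flanked by two enol carbons); without free formaldehyde, self-coupling to the symmetric methylene-bis compound should be suppressed.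

**Step 7**
Reactants: 15 2-acetyl-4-[(dimethylamino)methyl]-3,5-dihydroxy-6,6-dimethylcyclohexa-2,4-dien-1-one, 11 2-butanoyl-3,5-dihydroxy-6,6-dimethylcyclohexa-2,4-dien-1-one
Product: 17 2-acetyl-4-[(5-butanoyl-2,6-dihydroxy-3,3-dimethyl-4-oxocyclohexa-1,5-dien-1-yl)methyl]-3,5-dihydroxy-6,6-dimethylcyclohexa-2,4-dien-1-one (target), via methylidene trione 16 (not isolated)
Conditions: MeCN, 50 °C, N2 sweep; dilute HCl wash
Reagents that add atoms: none
Why: Thermal E1cB loss of dimethylamine gives the vinylogous quinone methide 16, which the single nucleophilic ring carbon (C4) of 11 should capture in a Michael addition (elimination–addition of a Mannich base); each partner has only one free ring position, so only the unsymmetrical dimer can form directly.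

**Compound list**

1 | 2,2,6-trimethyl-4H-1,3-dioxin-4-one | CC1=CC(=O)OC(C)(C)O1 | starting material
2 | lithium 2,2-dimethyl-6-methylidene-6H-1,3-dioxin-4-olate | [Li+].[O-]C1=CC(=C)OC(C)(C)O1 | intermediate
3 | 2,2-dimethyl-6-propyl-4H-1,3-dioxin-4-one | CCCC1=CC(=O)OC(C)(C)O1 | intermediate
4 | methyl 4-methyl-3-oxopentanoate | COC(=O)CC(=O)C(C)C | starting material
5 | methyl 4-methyl-3-(trimethylsilyloxy)pent-2-enoate (E/Z mixture) | COC(=O)C=C(O[Si](C)(C)C)C(C)C | intermediate
6 | lithium 1-methoxy-4-methyl-3-(trimethylsilyloxy)penta-1,3-dien-1-olate | [Li+].[O-]C(OC)=CC(O[Si](C)(C)C)=C(C)C | intermediate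
7 | 1-methoxy-4-methyl-1,3-bis(trimethylsilyloxy)penta-1,3-diene | COC(O[Si](C)(C)C)=CC(O[Si](C)(C)C)=C(C)C | intermediate
8 | butanoylketene (3-oxohex-1-en-1-one) | CCCC(=O)C=C=O | intermediate
9 | methyl 4,4-dimethyl-5-oxo-3,7-bis(trimethylsilyloxy)deca-2,6-dienoate (alkene geometry undefined) | COC(=O)C=C(O[Si](C)(C)C)C(C)(C)C(=O)C=C(CCC)O[Si](C)(C)C | intermediate
10 | methyl 4,4-dimethyl-3,5,7-trioxodecanoate | COC(=O)CC(=O)C(C)(C)C(=O)CC(=O)CCC | intermediate
11 | 2-butanoyl-3,5-dihydroxy-6,6-dimethylcyclohexa-2,4-dien-1-one | CCCC(=O)C1=C(O)C=C(O)C(C)(C)C1=O | intermediate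
12 | 2',4',6'-trihydroxyacetophenone | CC(=O)c1c(O)cc(O)cc1O | starting material
13 | 1-(2,4,6-trihydroxy-3-methylphenyl)ethan-1-one | CC(=O)c1c(O)cc(O)c(C)c1O | intermediate
14 | 2-acetyl-3,5-dihydroxy-6,6-dimethylcyclohexa-2,4-dien-1-one | CC(=O)C1=C(O)C=C(O)C(C)(C)C1=O | intermediate
15 | 2-acetyl-4-[(dimethylamino)methyl]-3,5-dihydroxy-6,6-dimethylcyclohexa-2,4-dien-1-one | CC(=O)C1=C(O)C(CN(C)C)=C(O)C(C)(C)C1=O | intermediate
16 | 2-acetyl-3-hydroxy-6,6-dimethyl-4-methylidenecyclohex-2-ene-1,5-dione | CC(=O)C1=C(O)C(=C)C(=O)C(C)(C)C1=O | intermediate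
17 | 2-acetyl-4-[(5-butanoyl-2,6-dihydroxy-3,3-dimethyl-4-oxocyclohexa-1,5-dien-1-yl)methyl]-3,5-dihydroxy-6,6-dimethylcyclohexa-2,4-dien-1-one | CCCC(=O)C1=C(O)C(CC2=C(O)C(C)(C)C(=O)C(C(C)=O)=C2O)=C(O)C(C)(C)C1=O | target

**Totals**

Total step count: 7. Longest linear sequence: 4 steps (steps 2, 3, 4 and 7, from methyl 4-methyl-3-oxopentanoate).

**Steps most likely to fail**

Step 4 (Proposed new method). The ketene may acylate the diene at its α-carbon or at oxygen instead of the hindered γ-terminus, ketene dimerisation may outrun capture, or the 2,2-dimethyl-1,3-dione may undergo retro-Claisen cleavage during the methoxide stage before the ring closes. The fallback uses known chemistry; it sets out from 4 and returns at 11. Deprotonation of 4 with NaH and then n-BuLi (THF, 0 °C) should give the sodium lithium dianion of methyl 4-methyl-3-oxopentanoate F1. Its γ-carbon should be acylated by acetyl chloride at −78 °C to methyl 4,4-dimethyl-3,5-dioxohexanoate F2, which forms the C1–C6 bond. Dieckmann cyclisation (NaOMe, MeOH, reflux) should then form the C2–C3 bond and give filicinic acid F3. C-Acylation of one of its two equivalent ring CH positions with butanoic acid in BF3·OEt2 (or butanoyl chloride/AlCl3) should give 11.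

Step 7. Retro-Mannich and retro-Michael steps may exchange the methylene unit between the two rings and scramble the product toward the two symmetric dimers, and 16 may dimerise. The fallback sets out from 14 and returns at 17. Three-component thiomethylation of 14 (paraformaldehyde, PhSH, cat. Et3N, EtOH) should give 2-acetyl-3,5-dihydroxy-6,6-dimethyl-4-[(phenylsulfanyl)methyl]cyclohexa-2,4-dien-1-one F7. Oxidation (mCPBA, CH2Cl2, −40 °C) should give 2-acetyl-3,5-dihydroxy-6,6-dimethyl-4-[(phenylsulfinyl)methyl]cyclohexa-2,4-dien-1-one F8. Its syn-elimination at 20–40 °C in the presence of 11 should release 16 without base or amine, and Michael addition of 11 then gives 17.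

Step 5. Each C-methylation leaves a still-nucleophilic enolate, so under-methylation, over-methylation at the second ring position and O-methylation compete with the desired double methylation at one carbon. The fallback replaces dearomatisation by de novo annulation; it sets out from 7 and 1 and returns at 14. Under the conditions of step 4, the commercial dioxinone 1 should release acetylketene F4, which should acylate 7 to methyl 4,4-dimethyl-5-oxo-3,7-bis(trimethylsilyloxy)octa-2,6-dienoate F5. Mg(OMe)2 in MeOH should unmask methyl 4,4-dimethyl-3,5,7-trioxooctanoate F6, whose Claisen closure gives 14. This route depends on the annulation of step 4 having been established.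

**Further compounds**

F1 | step 4 | sodium lithium dianion of methyl 4-methyl-3-oxopentanoate | [Na+].[Li+].[O-]C(OC)=CC([O-])=C(C)C
F2 | step 4 | methyl 4,4-dimethyl-3,5-dioxohexanoate | COC(=O)CC(=O)C(C)(C)C(C)=O
F3 | step 4 | filicinic acid (3,5-dihydroxy-4,4-dimethylcyclohexa-2,5-dien-1-one) | CC1(C)C(O)=CC(=O)C=C1O
F4 | step 5 | acetylketene (3-oxobut-1-en-1-one) | CC(=O)C=C=O
F5 | step 5 | methyl 4,4-dimethyl-5-oxo-3,7-bis(trimethylsilyloxy)octa-2,6-dienoate | COC(=O)C=C(O[Si](C)(C)C)C(C)(C)C(=O)C=C(C)O[Si](C)(C)C
F6 | step 5 | methyl 4,4-dimethyl-3,5,7-trioxooctanoate | COC(=O)CC(=O)C(C)(C)C(=O)CC(C)=O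
F7 | step 7 | 2-acetyl-3,5-dihydroxy-6,6-dimethyl-4-[(phenylsulfanyl)methyl]cyclohexa-2,4-dien-1-one | CC(=O)C1=C(O)C(CSc2ccccc2)=C(O)C(C)(C)C1=O
F8 | step 7 | 2-acetyl-3,5-dihydroxy-6,6-dimethyl-4-[(phenylsulfinyl)methyl]cyclohexa-2,4-dien-1-one (racemic at sulfur) | CC(=O)C1=C(O)C(CS(=O)c2ccccc2)=C(O)C(C)(C)C1=O
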